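The flavone is cut at O1–C8a and C4–C4a, the two bonds that join ring C to ring A. C8a and C4a are neighbouring ring A carbons. One bears the ring oxygen and the other the acyl carbon, so they map onto the two carbons of an aryne and onto the O–C(=O) unit of a carboxylic acid. Fluoride frees 3,4,6-trimethoxybenzyne from an ortho-silylaryl triflate, and the aryne inserts into the acyl–oxygen bond of 3-(2,5-dimethoxyphenyl)propiolic acid. One operation thus forms both bonds and brings in C2, C3, C4 and ring B, giving an ortho-hydroxyaryl ynone. A 6-endo closure of O1–C2 completes the target.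

Key step: step 6

Remark: flavone numbering (O1, C2, C3, C4, C4a, C5 to C8, C8a; rings A, B, C) is applied to the corresponding atoms of every intermediate. The target has no stereocentre and no double-bond geometry to control.

Step 1
Reactants: 1 2,4,5-trimethoxybenzaldehyde
Product: 3 2,4,5-trimethoxyphenol, via aryl formate 2 (not isolated)
Conditions: 30% aq H2O2, H2SO4 (cat.), MeOH, rt
Reagents that add atoms: hydrogen peroxide OO
Why: Acid-catalysed Dakin oxidation, in which the hydroperoxide adduct of the aldehyde undergoes Baeyer–Villiger-type migration of the very electron-rich aryl group and formate 2 is methanolysed in the same flask, while the acidic medium keeps the oxidation-prone product as the neutral phenol.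

Step 2
Reactants: 3 2,4,5-trimethoxyphenol
Product: 4 2,4,5-trimethoxyphenyl N-isopropylcarbamate
Conditions: i-PrNCO, Et3N (cat.), CH2Cl2, rt
Reagents that add atoms: isopropyl isocyanate CC(C)N=C=O
Why: Base-catalysed addition of the phenol O–H to the isocyanate (carbamoylation) installs a strong ortho-directing group that can later be removed under mild E1cB conditions.

Step 3
Reactants: 4 2,4,5-trimethoxyphenyl N-isopropylcarbamate
Product: 8 3,4,6-trimethoxy-2-(trimethylsilyl)phenyl N-isopropylcarbamate, via N-silyl carbamate 5 (not isolated), via aryllithium 6 (not isolated), via doubly silylated carbamate 7 (not isolated)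
Conditions: TBSOTf, TMEDA, Et2O, 0 °C to rt; n-BuLi (2 equiv), TMEDA, −78 °C; TMSCl, −78 °C to rt; aq NaHSO4
Reagents that add atoms: chlorotrimethylsilane C[Si](C)(C)Cl; tert-butyldimethylsilyl triflate CC(C)(C)[Si](C)(C)OS(=O)(=O)C(F)(F)F (its atoms stay only in 5 to 7 and are lost again on work-up)
Why: Directed ortho-metalation, in which the N–H is first masked as the N-silyl carbamate and the only free position ortho to the carbamate (the future C4a) lies between that group and a methoxy group, so both donors guide n-BuLi there ahead of the C–H flanked by two methoxy groups, TMSCl traps the aryllithium, and no electrophilic halogenating agent that could oxidise this hydroquinone-type ring is needed.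

Step 4
Reactants: 8 3,4,6-trimethoxy-2-(trimethylsilyl)phenyl N-isopropylcarbamate
Product: 10 3,4,6-trimethoxy-2-(trimethylsilyl)phenyl trifluoromethanesulfonate, via silylphenol 9 (not isolated)
Conditions: Et2NH, DBU, MeCN, 40 °C; then PhNTf2, 40 °C
Reagents that add atoms: N-phenylbis(trifluoromethanesulfonimide) O=S(=O)(N(c1ccccc1)S(=O)(=O)C(F)(F)F)C(F)(F)F
Why: DBU deprotonates the carbamate N–H, isopropyl isocyanate is expelled (E1cB) and trapped by Et2NH as a urea, and the phenoxide of 9 is then O-sulfonylated by PhNTf2 in the same flask, a non-acidic sequence that avoids protodesilylation.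

Step 5
Reactants: 11 2-iodo-1,4-dimethoxybenzene; 12 propiolic acid
Product: 13 3-(2,5-dimethoxyphenyl)propiolic acid
Conditions: Pd(PPh3)4 (2.5 mol %), DBU (2.5 equiv), DMSO, 35 °C; then aq HCl
Reagents that add atoms: none
Why: Copper-free Sonogashira coupling, in which zerovalent palladium inserts into the C–I bond and the DBU salt of propiolic acid couples at its terminal C–H, the low temperature and the absence of copper keeping the arylpropiolate from decarboxylating.

Step 6
Reactants: 10 3,4,6-trimethoxy-2-(trimethylsilyl)phenyl trifluoromethanesulfonate; 13 3-(2,5-dimethoxyphenyl)propiolic acid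
Product: 15 3-(2,5-dimethoxyphenyl)-1-(2-hydroxy-3,5,6-trimethoxyphenyl)prop-2-yn-1-one, via 3,4,6-trimethoxybenzyne 14 (not isolated)
Conditions: CsF (4 equiv), THF, sealed tube, 125 °C; aq NH4Cl
Reagents that add atoms: none
Why: Fluoride attacks silicon in 10 and triflate departs to give aryne 14; the cesium carboxylate of 13 adds through oxygen to one aryne carbon, the aryl anion born on the neighbouring carbon attacks the ester carbonyl through a four-membered transition state, and the strained adduct opens to the phenoxide of 15, a net insertion of the aryne into the acyl–oxygen bond that forms C8a–O1 and C4a–C4. The closest known reaction type is the fluoride-induced C–O insertion of arynes into carboxylic acids, arylpropiolic acids included, run in hot THF so that the intramolecular acyl transfer (an aryne version of the anionic Fries shift) outruns protonation of the aryl anion to the plain aryl ester. No ring is closed and no stereocentre is created. The selectivity needed is oxygen attack at C8a and not at C4a: the C5 methoxy is wedged between the C6 methoxy and the aryne, so it is twisted out of the ring plane, acts as a pure sigma acceptor that favours negative charge on C4a and screens that carbon, whereas the C8 methoxy can turn its methyl group toward C7–H and leaves C8a open, and the C6 methoxy, meta to C4a and para to C8a, adds a further inductive pull in the same sense. Since each aryne carbon still has an ortho methoxy group the bias is not absolute, and material from the reverse addition (5,7,8-trimethoxy series) is to be removed by chromatography here or after step 7. Any 15 that already closes to 16 in the basic medium is not lost, because step 7 takes the whole material to 16.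

Step 7
Reactants: 15 3-(2,5-dimethoxyphenyl)-1-(2-hydroxy-3,5,6-trimethoxyphenyl)prop-2-yn-1-one
Product: 16 2-(2,5-dimethoxyphenyl)-5,6,8-trimethoxy-4H-chromen-4-one (target)
Conditions: DMAP (20 mol %), DMF, 40 °C
Reagents that add atoms: none
Why: DMAP-catalysed oxa-Michael cyclisation, in which the nucleophilic amine adds to the ynone beta-carbon C2, the C8a phenol attacks the same carbon and DMAP leaves, so that only the 6-endo mode (O1–C2, flavone) and not the 5-exo mode (aurone) is open.

Compound list
1 | 2,4,5-trimethoxybenzaldehyde | COc1cc(OC)c(C=O)cc1OC | starting material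
2 | 2,4,5-trimethoxyphenyl formate | COc1cc(OC)c(OC=O)cc1OC | intermediate
3 | 2,4,5-trimethoxyphenol | COc1cc(OC)c(O)cc1OC | intermediate
4 | 2,4,5-trimethoxyphenyl N-isopropylcarbamate | COc1cc(OC)c(OC(=O)NC(C)C)cc1OC | intermediate
5 | 2,4,5-trimethoxyphenyl N-(tert-butyldimethylsilyl)-N-isopropylcarbamate | COc1cc(OC)c(OC(=O)N(C(C)C)[Si](C)(C)C(C)(C)C)cc1OC | intermediate
6 | 2-lithio-3,4,6-trimethoxyphenyl N-(tert-butyldimethylsilyl)-N-isopropylcarbamate | COc1cc(OC)c(OC(=O)N(C(C)C)[Si](C)(C)C(C)(C)C)c([Li])c1OC | intermediate
7 | 3,4,6-trimethoxy-2-(trimethylsilyl)phenyl N-(tert-butyldimethylsilyl)-N-isopropylcarbamate | COc1cc(OC)c(OC(=O)N(C(C)C)[Si](C)(C)C(C)(C)C)c([Si](C)(C)C)c1OC | intermediate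
8 | 3,4,6-trimethoxy-2-(trimethylsilyl)phenyl N-isopropylcarbamate | COc1cc(OC)c(OC(=O)NC(C)C)c([Si](C)(C)C)c1OC | intermediate
9 | 3,4,6-trimethoxy-2-(trimethylsilyl)phenol | COc1cc(OC)c(O)c([Si](C)(C)C)c1OC | intermediate
10 | 3,4,6-trimethoxy-2-(trimethylsilyl)phenyl trifluoromethanesulfonate | COc1cc(OC)c(OC)c([Si](C)(C)C)c1OS(=O)(=O)C(F)(F)F | intermediate
11 | 2-iodo-1,4-dimethoxybenzene | COc1ccc(OC)c(I)c1 | starting material
12 | propiolic acid | C#CC(=O)O | starting material
13 | 3-(2,5-dimethoxyphenyl)propiolic acid | OC(=O)C#Cc1cc(OC)ccc1OC | intermediate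
14 | 3,4,6-trimethoxybenzyne | COC1=CC(OC)=C(OC)C#C1 | intermediate
15 | 3-(2,5-dimethoxyphenyl)-1-(2-hydroxy-3,5,6-trimethoxyphenyl)prop-2-yn-1-one | COc1ccc(OC)c(C#CC(=O)c2c(O)c(OC)cc(OC)c2OC)c1 | intermediate
16 | 2-(2,5-dimethoxyphenyl)-5,6,8-trimethoxy-4H-chromen-4-one | COc1ccc(OC)c(-c2cc(=O)c3c(OC)c(OC)cc(OC)c3o2)c1 | target

Total step count: 7. Longest linear sequence: 6 (steps 1, 2, 3, 4, 6, 7).

Steps most likely to fail

Step 6.
- **What may go wrong:** the carboxylate oxygen attacks the wrong aryne carbon (C4a in place of C8a), the aryl anion is protonated before the acyl group is transferred, or the propiolate decarboxylates thermally.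
- **Fallback:** it sets out from 4 and 13 and comes back at 15. Acid 13 is coupled with MeNHOMe·HCl (EDC·HCl, Et3N, CH2Cl2) to give N-methoxy-N-methyl-3-(2,5-dimethoxyphenyl)prop-2-ynamide F1. Carbamate 4 is taken through 5 to aryllithium 6 exactly as in step 3. Its C–Li bond already sits on C4a, and 6 is quenched at −78 °C by F1 in place of TMSCl. This gives 2-[3-(2,5-dimethoxyphenyl)prop-2-ynoyl]-3,4,6-trimethoxyphenyl N-(tert-butyldimethylsilyl)-N-isopropylcarbamate F2. Aqueous NaHSO4 work-up removes the N-silyl group and gives 2-[3-(2,5-dimethoxyphenyl)prop-2-ynoyl]-3,4,6-trimethoxyphenyl N-isopropylcarbamate F3. Et2NH and DBU in MeCN then remove the carbamate as in step 4 and free 15, which under these amine conditions should go on to 16. Directed ortho-metalation and acylation thus replace the aryne, and the position of lithium fixes the regiochemistry.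

Step 3.
- **What may go wrong:** lithiation occurs at the competing site between the two methoxy groups, double lithiation takes place, or the carbamoyl group migrates by an anionic ortho-Fries shift on warming.
- **Fallback:** it sets out from 3 and comes back at 9 (as its lithium salt), so it also bypasses the carbamate cleavage of step 4. NBS in CH2Cl2 at −78 to 0 °C brominates ortho to the free hydroxyl, the strongest donor, to give 2-bromo-3,4,6-trimethoxyphenol F4. HMDS in refluxing THF gives (2-bromo-3,4,6-trimethoxyphenoxy)trimethylsilane F5. n-BuLi in THF at −78 °C triggers bromine–lithium exchange and a retro-Brook oxygen-to-carbon silyl shift to the lithium salt of 9. Tf2O added to the same flask converts this salt to 10.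

Step 5.
- **What may go wrong:** the coupled propiolate decarboxylates and is arylated a second time, or oxidative addition to the electron-rich, ortho-substituted iodide is sluggish.
- **Fallback:** it sets out from 11 and comes back at 13. Sonogashira coupling of 11 with trimethylsilylacetylene (PdCl2(PPh3)2, CuI, Et3N, rt to 50 °C) gives [(2,5-dimethoxyphenyl)ethynyl]trimethylsilane F6. K2CO3 in MeOH gives 2-ethynyl-1,4-dimethoxybenzene F7. Deprotonation by n-BuLi in THF at −78 °C, a CO2 quench and acidification then give 13. The carboxyl carbon is thus attached last, when no palladium is present.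

Further compounds
F1 | step 6 | N-methoxy-N-methyl-3-(2,5-dimethoxyphenyl)prop-2-ynamide | CON(C)C(=O)C#Cc1cc(OC)ccc1OC
F2 | step 6 | 2-[3-(2,5-dimethoxyphenyl)prop-2-ynoyl]-3,4,6-trimethoxyphenyl N-(tert-butyldimethylsilyl)-N-isopropylcarbamate | COc1ccc(OC)c(C#CC(=O)c2c(OC(=O)N(C(C)C)[Si](C)(C)C(C)(C)C)c(OC)cc(OC)c2OC)c1
F3 | step 6 | 2-[3-(2,5-dimethoxyphenyl)prop-2-ynoyl]-3,4,6-trimethoxyphenyl N-isopropylcarbamate | COc1ccc(OC)c(C#CC(=O)c2c(OC(=O)NC(C)C)c(OC)cc(OC)c2OC)c1
F4 | step 3 | 2-bromo-3,4,6-trimethoxyphenol | COc1cc(OC)c(O)c(Br)c1OC
F5 | step 3 | (2-bromo-3,4,6-trimethoxyphenoxy)trimethylsilane | COc1cc(OC)c(O[Si](C)(C)C)c(Br)c1OC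
F6 | step 5 | [(2,5-dimethoxyphenyl)ethynyl]trimethylsilane | COc1ccc(OC)c(C#C[Si](C)(C)C)c1
F7 | step 5 | 2-ethynyl-1,4-dimethoxybenzene | COc1ccc(OC)c(C#C)c1
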